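(The readings were generated by integration with constants of no real substance, and the scatter is random.)

One per molar is the unit of the number I carry: target set against the share left out of target and against the partner not in target.

| setting | Wednesday's | Tuesday's | Monday's | flask |
|---|---|---|---|---|
| starting material | 0.15 M | 0.35 M | 0.23 M | 0.23 M |
| partner | 2 equiv | 2 equiv | 1 equiv | 2.00 equiv |
| remark | run made earlier | run made earlier | run made earlier |  |
| time |  |  |  | 5.0 h |

| run | time / h | starting material / % | target / % |
|---|---|---|---|
| Wednesday's | 0.417 | 4 | 84 |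
| Wednesday's | 1.33 | 6 | 86 |
| Wednesday's | 2.00 | 1 | 79 |
| Wednesday's | 3.00 | 0 | 86 |
| Wednesday's | 5.00 | 0 | 86 |
| Wednesday's | 6.00 | 1 | 87 |
| Tuesday's | 0.417 | 4 | 95 |
| Tuesday's | 1.33 | 0 | 93 |
| Tuesday's | 2.00 | 1 | 94 |
| Tuesday's | 3.00 | 1 | 90 |
| Tuesday's | 5.00 | 6 | 96 |
| Tuesday's | 6.00 | 1 | 91 |
| Monday's | 0.500 | 11 | 70 |
| Monday's | 0.833 | 9 | 66 |
| Monday's | 1.50 | 7 | 67 |
| Monday's | 3.00 | 6 | 65 |
| Monday's | 6.00 | 11 | 67 |

(scatter of a reading: 2 percentage points)



- share of the starting material used up at 5.0 h
- target at 5.0 h, in percent of the starting material charged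

| run | c(starting material) | partner | mean target | share left | c(partner not in target) | Q |
|---|---|---|---|---|---|---|
| Monday's | 0.23 M | 1 equiv | 67.0% | 33.0% | 0.0759 M | 26.7 /M |
| Tuesday's | 0.35 M | 2 equiv | 93.2% | 6.80% | 0.374 M | 36.5 /M |
| Wednesday's | 0.15 M | 2 equiv | 84.7% | 15.3% | 0.173 M | 31.9 /M |

Target shows no steady drift in the readings of Monday's, Tuesday's or Wednesday's run, so I treat each plateau as a balance. Tuesday's run, at the same equivalents as Wednesday's but the larger charge, leaves 6.80% against 15.3%. Monday's run, with 1 equiv, leaves 33.0%, the most of the three. Yet the share left spans a factor of 4.85 and the last column a factor of 1.37, so I take the mean reading, 31.7 /M, as my holding constant Q, an apparent equilibrium constant: target over share left times c(partner not in target).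

In the flask, with 2.00 equiv, a share left x makes c(partner not in target) equal to c(starting material) times one plus x. Solving gives x = 11.0%, so I commit to 89.0% target. Starting material in the two runs at that ratio averages 2.08%, less than x, so I put conversion at 97.9%.

The forecast, reached otherwise, gives 99% (96% to 100%) and 90% target (86% to 93%), on “a first-order side reaction of the starting material competing with bimolecular coupling”.

    starting material ⇌ open intermediate (K = 2.90, k = 0.00660 /s)
    partner → second intermediate (k = 0.00340 /s)
    open intermediate + second intermediate ⇌ target (K = 43.0 /M, k = 0.0280 /M/s)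

The flask gives 97.2% conversion and 89.1% target; at 5.00 h it holds 2.80% starting material and 8.12% open intermediate, with the second intermediate at 0.255 M and 0% partner. Its own Q is 32.0 /M. A neighbouring flask takes 8.00 equiv of partner, with the starting material and time held. The same equation with that larger excess leaves x = 1.92%, so I reckon 98.1% target, and that flask gives 98.1%.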